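**Retrosynthetic overview**

- The C2 bromine is put in last by ipso-bromodecarboxylation of the indole-2-carboxylic acid, which comes from an N-Boc indole-2-carboxylate methyl ester by hydrolysis.
- Key disconnection: N1–C7a and C3–C3a of the pyrrole ring are cut together. C3a and C7a are neighbouring benzenoid carbons, C3a next to C4–Br and C7a next to C7–H. That is the pattern of 3,4,5-tribromobenzyne, whose triple bond is polarised by the flanking bromine, so nitrogen goes to the distal carbon and carbon to the proximal one.
- The partner is a Boc-amino ketene dithioacetal ester. It supplies N1, C2 (with the ester as placeholder for bromine) and C3 with its methylsulfanyl group; the second methylsulfanyl group is the leaving group that aromatises the ring.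
- The aryne precursor (ortho-silyl aryl triflate) comes from 3,4,5-tribromophenol by carbamate-directed ortho-silylation. The dithioacetal comes from methyl N-Boc-glycinate, carbon disulfide and iodomethane.
- Ring order: the benzene ring is bought; the pyrrole ring is the only ring formed, in the key step.

Key step: step 5

Remark: the carbamate silylated in situ in step 2 is drawn as its N-silyl form; the O-silyl imidate tautomer would behave the same way.

**Route**

Step 1
Reactants: 1 3,4,5-tribromophenol
Product: 2 3,4,5-tribromophenyl N-(propan-2-yl)carbamate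
Conditions: iPrNCO, Et3N (cat.), CH2Cl2, rt
Reagents that add atoms: isopropyl isocyanate, CC(C)N=C=O
Why: Base-catalysed addition of the phenol to the isocyanate (carbamoylation) should give the N-monoalkyl carbamate, which directs ortho-metalation and is later removed under mild E1cB conditions.

Step 2
Reactants: 2 3,4,5-tribromophenyl N-(propan-2-yl)carbamate
Product: 5 3,4,5-tribromo-2-(trimethylsilyl)phenyl N-(propan-2-yl)carbamate, via N-TBS carbamate 3 (not isolated), via N-TBS C-TMS carbamate 4 (not isolated)
Conditions: TBSOTf, TMEDA, Et2O, 0 °C to rt; then TMSCl, LiN(iPr)2 (1.2 equiv), THF, −78 °C; aq. NaHSO4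
Reagents that add atoms: chlorotrimethylsilane, C[Si](C)(C)Cl
Why: Directed ortho-metalation of an O-aryl carbamate with in-situ N-silylation and in-situ chlorosilane trapping: the two equivalent ring C–H positions lie between the carbamate oxygen and a bromine, so the amide base deprotonates there without the bromine–lithium exchange an alkyllithium would cause, and the chlorosilane traps the aryllithium before it can lose LiBr or rearrange.

Step 3
Reactants: 5 3,4,5-tribromo-2-(trimethylsilyl)phenyl N-(propan-2-yl)carbamate
Product: 7 3,4,5-tribromo-2-(trimethylsilyl)phenyl trifluoromethanesulfonate, via silylphenol 6 (not isolated)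
Conditions: DBU, Et2NH, MeCN, 40 °C; then PhNTf2, rt
Reagents that add atoms: N-phenylbis(trifluoromethanesulfonimide), O=S(=O)(N(c1ccccc1)S(=O)(=O)C(F)(F)F)C(F)(F)F
Why: E1cB cleavage of the N–H carbamate by DBU (the isocyanate is scavenged by diethylamine as a urea) should free the phenoxide, which is triflated in the same pot; this is the usual one-pot entry to ortho-silyl aryl triflates.

Step 4
Reactants: 8 methyl N-(tert-butoxycarbonyl)glycinate, 9 carbon disulfide, 10 iodomethane
Product: 13 methyl 2-[(tert-butoxycarbonyl)amino]-3,3-bis(methylsulfanyl)prop-2-enoate, via glycinate dianion 11 (not isolated), via dithiocarboxylate 12 (not isolated)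
Conditions: LiN(SiMe3)2 (2.05 equiv), THF, −78 °C; CS2, −78 °C; MeI (2.1 equiv), −78 °C to 0 °C
Reagents that add atoms: carbon disulfide, S=C=S; iodomethane, CI
Why: Two equivalents of amide base should give the chelated N,C-dianion of the glycinate, whose carbon adds to carbon disulfide (enolate dithiocarboxylation); S-methylation, proton shift from the now acidic α-C–H to nitrogen and a second S-methylation then give the ketene dithioacetal with the N–H intact.

Step 5
Reactants: 7 3,4,5-tribromo-2-(trimethylsilyl)phenyl trifluoromethanesulfonate, 13 methyl 2-[(tert-butoxycarbonyl)amino]-3,3-bis(methylsulfanyl)prop-2-enoate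
Product: 15 1-tert-butyl 2-methyl 4,5,6-tribromo-3-(methylsulfanyl)-1H-indole-1,2-dicarboxylate, via 3,4,5-tribromobenzyne 14 (not isolated)
Conditions: Bu4N[Ph3SiF2] (3 equiv), THF, rt, slow addition of 7 (2.5 equiv)
Reagents that add atoms: none
Why: Proposed new method: fluoride attacks silicon in 7 and the aryl anion expels triflate to give aryne 14, while fluoride also deprotonates the carbamate N–H of 13; the nitrogen anion adds to the aryne carbon remote from C–Br (the future C7a), the aryl anion formed at the future C3a adds to the bis(methylsulfanyl) carbon of the enoate, and the ester enolate expels methanethiolate to give the aromatic indole with one sulfur left on C3. The closest known reaction type is the fluoride-induced annulation of arynes with N-Boc dehydroalanine esters to indoline-2-carboxylates, together with addition–elimination at ketene dithioacetals; combining them with thiolate loss to reach the indole directly has not been shown. The pyrrole ring closes by 5-endo-trig conjugate addition of the aryl anion, as in the indoline case. No stereocentre is formed. The step needs regioselectivity at the aryne, which the bromine beside the triple bond should secure because its inductive pull distorts the aryne so that nucleophiles attack the distal carbon and the charge develops next to C–Br; it also needs ring closure to outrun protonation and bromide loss of the ortho-bromoaryl anion, which the non-protic THF medium and the acceptor held four atoms away are meant to favour. Compound 7 is used in excess because the released thiolate also captures aryne.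

Step 6
Reactants: 15 1-tert-butyl 2-methyl 4,5,6-tribromo-3-(methylsulfanyl)-1H-indole-1,2-dicarboxylate
Product: 17 4,5,6-tribromo-3-(methylsulfanyl)-1H-indole-2-carboxylic acid, via N-H methyl ester 16 (not isolated)
Conditions: LiOH, THF/MeOH/H2O, 50 °C; then aq. HCl
Reagents that add atoms: lithium hydroxide (its oxygen becomes the acid OH), [Li+].[OH-]
Why: Nucleophilic acyl substitution by hydroxide should first cleave the azolide-like indole N-carbamate and then saponify the methyl ester, giving the acid on acidification; the aryl bromides and the thioether are inert to these conditions.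

Step 7
Reactants: 17 4,5,6-tribromo-3-(methylsulfanyl)-1H-indole-2-carboxylic acid
Product: 18 2,4,5,6-tetrabromo-3-(methylsulfanyl)-1H-indole
Conditions: NBS (1.0 equiv), LiOAc (cat.), DMF, 0 °C to rt, dark
Reagents that add atoms: N-bromosuccinimide, O=C1CCC(=O)N1Br
Why: Ipso-bromodecarboxylation (Hunsdiecker-type halodecarboxylation of an electron-rich heteroaryl acid): electrophilic bromine should attack C2, the cation at C3 being stabilised by the methylsulfanyl group, and loss of CO2 restores the indole with bromine at C2.

**Compound list**

1 | 3,4,5-tribromophenol | Oc1cc(Br)c(Br)c(Br)c1 | starting material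
2 | 3,4,5-tribromophenyl N-(propan-2-yl)carbamate | CC(C)NC(=O)Oc1cc(Br)c(Br)c(Br)c1 | intermediate
3 | 3,4,5-tribromophenyl N-[tert-butyl(dimethyl)silyl]-N-(propan-2-yl)carbamate | CC(C)N(C(=O)Oc1cc(Br)c(Br)c(Br)c1)[Si](C)(C)C(C)(C)C | intermediate
4 | 3,4,5-tribromo-2-(trimethylsilyl)phenyl N-[tert-butyl(dimethyl)silyl]-N-(propan-2-yl)carbamate | CC(C)N(C(=O)Oc1cc(Br)c(Br)c(Br)c1[Si](C)(C)C)[Si](C)(C)C(C)(C)C | intermediate
5 | 3,4,5-tribromo-2-(trimethylsilyl)phenyl N-(propan-2-yl)carbamate | CC(C)NC(=O)Oc1cc(Br)c(Br)c(Br)c1[Si](C)(C)C | intermediate
6 | 3,4,5-tribromo-2-(trimethylsilyl)phenol | Oc1cc(Br)c(Br)c(Br)c1[Si](C)(C)C | intermediate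
7 | 3,4,5-tribromo-2-(trimethylsilyl)phenyl trifluoromethanesulfonate | C[Si](C)(C)c1c(OS(=O)(=O)C(F)(F)F)cc(Br)c(Br)c1Br | intermediate
8 | methyl N-(tert-butoxycarbonyl)glycinate | COC(=O)CNC(=O)OC(C)(C)C | starting material
9 | carbon disulfide | S=C=S | starting material
10 | iodomethane | CI | starting material
11 | dilithium N,C-dianion (chelated enolate) of methyl N-(tert-butoxycarbonyl)glycinate | [Li+].[Li+].COC([O-])=C[N-]C(=O)OC(C)(C)C | intermediate
12 | dilithium 2-[(tert-butoxycarbonyl)azanidyl]-3-methoxy-3-oxopropanedithioate | [Li+].[Li+].COC(=O)C([N-]C(=O)OC(C)(C)C)C(=S)[S-] | intermediate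
13 | methyl 2-[(tert-butoxycarbonyl)amino]-3,3-bis(methylsulfanyl)prop-2-enoate | COC(=O)C(NC(=O)OC(C)(C)C)=C(SC)SC | intermediate
14 | 3,4,5-tribromobenzyne | BrC1=C(Br)C(Br)=CC#C1 | intermediate
15 | 1-tert-butyl 2-methyl 4,5,6-tribromo-3-(methylsulfanyl)-1H-indole-1,2-dicarboxylate | COC(=O)c1c(SC)c2c(Br)c(Br)c(Br)cc2n1C(=O)OC(C)(C)C | intermediate
16 | methyl 4,5,6-tribromo-3-(methylsulfanyl)-1H-indole-2-carboxylate | COC(=O)c1[nH]c2cc(Br)c(Br)c(Br)c2c1SC | intermediate
17 | 4,5,6-tribromo-3-(methylsulfanyl)-1H-indole-2-carboxylic acid | OC(=O)c1[nH]c2cc(Br)c(Br)c(Br)c2c1SC | intermediate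
18 | 2,4,5,6-tetrabromo-3-(methylsulfanyl)-1H-indole | CSc1c(Br)[nH]c2cc(Br)c(Br)c(Br)c12 | target

**Step count and risks**

Total step count: 7. Longest linear sequence: 6 steps (steps 1, 2, 3, 5, 6, 7); step 4 is a one-step side branch.

Steps most likely to fail:

Step 5 (the proposed new method). The ortho-bromoaryl anion formed after N-arylation may be protonated or may lose bromide to a second aryne before it closes the ring. The thioether sulfur atoms may add to the aryne in place of nitrogen, and the released thiolate competes for aryne. The fallback avoids arynes altogether and uses known chemistry, setting out from 1 and returning at 18. Phenol 1 is O-alkylated with 2-bromo-2-methylpropanamide (NaOH, N,N-dimethylacetamide, rt) to 2-methyl-2-(3,4,5-tribromophenoxy)propanamide F1. Warming with more NaOH brings about the Smiles rearrangement to 2-hydroxy-2-methyl-N-(3,4,5-tribromophenyl)propanamide F2, and aqueous NaOH at reflux hydrolyses this to 3,4,5-tribromoaniline F3, which can also simply be bought. A Gassman indole synthesis follows: tert-butyl hypochlorite in CH2Cl2 at −70 °C gives N-chloro-3,4,5-tribromoaniline F4; methylthioacetaldehyde dimethyl acetal gives the azasulfonium salt (2,2-dimethoxyethyl)(methyl)[(3,4,5-tribromophenyl)amino]sulfonium chloride F5; Et3N triggers the [2,3]-sigmatropic shift to racemic 3,4,5-tribromo-2-[2,2-dimethoxy-1-(methylsulfanyl)ethyl]aniline F6. Both ortho positions of the aniline are equivalent, so only one regioisomer can arise. Ethereal HCl closes the ring to 4,5,6-tribromo-3-(methylsulfanyl)-1H-indole F7, and one equivalent of NBS in CH2Cl2 at 0 °C should brominate the free C2 position to give 18.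

Step 2. Bromine–lithium scrambling between ring positions, loss of LiBr from the ortho-bromoaryllithium, silylation at both ortho positions or anionic Fries migration of the carbamoyl group may erode the mono-silylation. The fallback places silicon by halogen–metal exchange and O-to-C silyl migration instead of deprotonation; it sets out from 1 and returns at 7. Mono-iodination of 1 ortho to the hydroxyl (N-iodosuccinimide, one equivalent, cat. TsOH, MeCN) gives 3,4,5-tribromo-2-iodophenol F8, and hexamethyldisilazane in THF at reflux gives (3,4,5-tribromo-2-iodophenoxy)trimethylsilane F9. n-BuLi in THF at −100 °C exchanges the iodine selectively to give (3,4,5-tribromo-2-lithiophenoxy)trimethylsilane F10, which undergoes retro-Brook rearrangement to the lithium salt of 6. Quenching with Tf2O in the same flask gives 7.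

Step 4. Dithiocarboxylation at nitrogen instead of carbon if the dianion is incompletely formed, attack of the intermediate thiolate on the carbamate carbonyl, or N-methylation by excess iodomethane may divert the reaction. The fallback installs nitrogen last by a Curtius rearrangement; it sets out from 9 and 10, with commercial tert-butyl methyl malonate as the carbon acid, and returns at 13. K2CO3, 9 and 10 in DMF give 1-tert-butyl 3-methyl 2-[bis(methylsulfanyl)methylidene]propanedioate F11, and trifluoroacetic acid in CH2Cl2 removes the tert-butyl ester to give 2-(methoxycarbonyl)-3,3-bis(methylsulfanyl)prop-2-enoic acid F12. Diphenylphosphoryl azide and Et3N in toluene give 2-(methoxycarbonyl)-3,3-bis(methylsulfanyl)prop-2-enoyl azide F13, which on heating to 80 °C rearranges to methyl 2-isocyanato-3,3-bis(methylsulfanyl)prop-2-enoate F14. Trapping with tert-butanol gives 13.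

**Further compounds**

F1 | step 5 | 2-methyl-2-(3,4,5-tribromophenoxy)propanamide | CC(C)(Oc1cc(Br)c(Br)c(Br)c1)C(N)=O
F2 | step 5 | 2-hydroxy-2-methyl-N-(3,4,5-tribromophenyl)propanamide | CC(C)(O)C(=O)Nc1cc(Br)c(Br)c(Br)c1
F3 | step 5 | 3,4,5-tribromoaniline | Nc1cc(Br)c(Br)c(Br)c1
F4 | step 5 | N-chloro-3,4,5-tribromoaniline | ClNc1cc(Br)c(Br)c(Br)c1
F5 | step 5 | (2,2-dimethoxyethyl)(methyl)[(3,4,5-tribromophenyl)amino]sulfonium chloride | C[S+](CC(OC)OC)Nc1cc(Br)c(Br)c(Br)c1.[Cl-]
F6 | step 5 | 3,4,5-tribromo-2-[2,2-dimethoxy-1-(methylsulfanyl)ethyl]aniline (racemic) | COC(OC)C(SC)c1c(N)cc(Br)c(Br)c1Br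
F7 | step 5 | 4,5,6-tribromo-3-(methylsulfanyl)-1H-indole | CSc1c[nH]c2cc(Br)c(Br)c(Br)c12
F8 | step 2 | 3,4,5-tribromo-2-iodophenol | Oc1cc(Br)c(Br)c(Br)c1I
F9 | step 2 | (3,4,5-tribromo-2-iodophenoxy)trimethylsilane | C[Si](C)(C)Oc1cc(Br)c(Br)c(Br)c1I
F10 | step 2 | (3,4,5-tribromo-2-lithiophenoxy)trimethylsilane | [Li]c1c(O[Si](C)(C)C)cc(Br)c(Br)c1Br
F11 | step 4 | 1-tert-butyl 3-methyl 2-[bis(methylsulfanyl)methylidene]propanedioate | COC(=O)C(C(=O)OC(C)(C)C)=C(SC)SC
F12 | step 4 | 2-(methoxycarbonyl)-3,3-bis(methylsulfanyl)prop-2-enoic acid | COC(=O)C(C(O)=O)=C(SC)SC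
F13 | step 4 | 2-(methoxycarbonyl)-3,3-bis(methylsulfanyl)prop-2-enoyl azide | COC(=O)C(C(=O)N=[N+]=[N-])=C(SC)SC
F14 | step 4 | methyl 2-isocyanato-3,3-bis(methylsulfanyl)prop-2-enoate | COC(=O)C(N=C=O)=C(SC)SC
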